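The time of reading was the question for the next run: 25 s as on Wednesday's, or 80 s as on Monday's, from the same charges.

    starting material ⇌ open intermediate (K1 = 0.94, k1 = 0.057 /s)
    partner → second intermediate (k2 = 0.38 /s)
    open intermediate + second intermediate → target (k3 = 6.0 /M/s)
    2 open intermediate → homo product (k4 = 8.7 /M/s)
    starting material + open intermediate → side product (k5 = 0.57 /M/s)

in all of them: starting material 20 mM; partner 30.0 mM

| charge | time |
|---|---|
| Wednesday's | 25 s |
| Monday's | 80 s |

- which of these there is most of at the end, counted by the starting material in it, Wednesday's (side product / open intermediate / target / starting material / homo product)
- which of these there is most of at the end, counted by the starting material in it, Monday's (side product / open intermediate / target / starting material / homo product)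
- how much there is at the end of the one of these that leads, in percent of the starting material charged: Wednesday's
- how much there is at the end of the one of these that leads, in percent of the starting material charged: Monday's

- in percentages every species weighs as the starting material in it: one homo product or side product counts as two
- a doubled species enters its step squared and goes two at a time
- run time (Wednesday's): 25 s

I watched one fraction of the charge, the pool: whatever is still starting material or open intermediate. The partner turns into second intermediate with a life of 2.63 s, and as a simplification I took the second intermediate at its full charge from the start. That makes trapping a pseudo-first-order step, and the pool then falls exponentially:

fall-back of open intermediate = 0.0606 /s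

trapping of open intermediate = 0.180 /s

pool rate = k1 × trapping / (trapping + fall-back) = 0.0426 /s

half-life = ln(2) / pool rate = 16.3 s

This pool half-life, the time in which the pool falls by half with the trap at full charge, is longer than the partner's life, so the second intermediate forms early, but trapping also uses it up, and holding it at full charge remained my assumption. It gave these pool fractions:

at 25 s: 34.4 %

at 80 s: 3.30 %

For the part that leaves the pool, I took open intermediate as 19.2 % of the charge. Its loss to homo product then runs at 0.0666 /s, slower than trapping, so target receives 73.0 %. I therefore reckoned target at 47.8 % on Wednesday's, ahead of the pool left there, and at 70.6 % on Monday's. I decided to leave the next run to 80 s and to watch the pool.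

The forecast named target for both flasks, at 41 % and 71 %, in the words “The slow ring-opening step limits the overall rate”, and its Wednesday's figure stood below mine.

Wednesday's gave target at 41.7 %, and Monday's gave target at 70.7 %. At 25.0 s, Wednesday's pool stood at 41.8 %, above my 34.4 %, with second intermediate at 21.7 mM. Carrying that pool forward 55.0 s at the pool half-life of 16.3 s gives 4.03 %. Monday's, from the same charges, held 6.61 % in its pool at 80.0 s.

The constants were set for the occasion.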